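**Retrosynthetic overview**
1. The caffeate is attached last by esterification of the C15 alcohol of a 2-O-silylated labd-7-en-15-ol with bis-silylated caffeic acid.
2. Rings A and B come from one cation–olefin cascade of an open-chain (E,E)-diene: ionisation of a tertiary methyl ether at C4, C4–C5 closes ring A first, C9–C10 then closes ring B, and proton loss gives C7=C8. The C2 silyloxy group, equatorial in the chair, passes its configuration on to C5, C10 and C9.
3. The open chain is made in one three-component operation from a C3–C4 boronic ester, a vinyl Grignard reagent (C1–C2) and a C5–C15 alkenyl bromide: palladium forms C2–C3 and C1–C10 together, the ligand sets C2, and the C–B bond becomes the C2–OH.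
4. Enabling feature: in ring A the carbinol carbon C2 lies between two unsubstituted methylenes, C1 and C3, and C1 is bonded to C10, which is an sp2 alkene carbon in the open-chain form of rings A and B. The unit C3H2–C2H(OH)–C1H2–C10(sp2) is what a vinylboron unit leaves after 1,2-shift, coupling and oxidation.
5. The alkenyl bromide comes from (S)-citronellol (source of C13) by allylic oxidation, propargylation–methylation and hydrozirconation–bromination.

Key step: step 7

Remark: labdane numbering (C1–C20) is used for all skeleton atoms, also in open-chain intermediates; 1-bromo-2-methoxy-2-methylpropane is taken as a purchasable building block, and (Sp,Sp)-MandyPhos is assumed to be the ligand antipode that gives the 13R boronate (the other antipode is used if the sense is opposite).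

**Step 1**
Reactants: 1 (S)-citronellol, (3S)-3,7-dimethyloct-6-en-1-ol
Product: 2 (3S)-3,7-dimethyloct-6-en-1-yl pivalate
Conditions: PivCl, pyridine, DMAP (cat.), CH2Cl2, 0 °C to rt
Reagents that add atoms: pivaloyl chloride, CC(C)(C)C(=O)Cl
Why: Acylation of the primary alcohol by the acid chloride (nucleophilic catalysis by DMAP) gives a hindered ester that survives the carbanion, hydride and Lewis acid steps ahead; the C13 stereocentre comes unchanged from the chiral pool.

**Step 2**
Reactants: 2 (3S)-3,7-dimethyloct-6-en-1-yl pivalate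
Product: 3 (3S,6E)-8-hydroxy-3,7-dimethyloct-6-en-1-yl pivalate
Conditions: SeO2 (cat.), t-BuOOH, salicylic acid (cat.), CH2Cl2, rt
Reagents that add atoms: tert-butyl hydroperoxide, CC(C)(C)OO (oxygen passed on through selenium dioxide, O=[Se]=O)
Why: Allylic oxidation with SeO2 (ene reaction, then 2,3-sigmatropic shift of the allylseleninic acid, SeO2 regenerated by t-BuOOH) attacks the methyl group trans to the chain on the more substituted alkene carbon and so gives the (E)-allylic alcohol, which fixes the geometry of the later C8=C9 alkene.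

**Step 3**
Reactants: 3 (3S,6E)-8-hydroxy-3,7-dimethyloct-6-en-1-yl pivalate
Product: 4 (3S,6E)-8-bromo-3,7-dimethyloct-6-en-1-yl pivalate
Conditions: CBr4, PPh3, CH2Cl2, 0 °C
Reagents that add atoms: carbon tetrabromide, BrC(Br)(Br)Br
Why: Appel reaction: the oxyphosphonium ion of the primary allylic alcohol is displaced by bromide without allylic shift and with the (E) geometry intact.

**Step 4**
Reactants: 4 (3S,6E)-8-bromo-3,7-dimethyloct-6-en-1-yl pivalate
Product: 6 (3S,6E)-3,7-dimethyldodec-6-en-10-yn-1-yl pivalate, via lithium acetylide 5 (not isolated)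
Conditions: propyne, n-BuLi (2 equiv), TMEDA, Et2O/hexane, −78 °C to rt; 4, THF, −78 °C; then MeI, −78 °C to rt
Reagents that add atoms: propyne, CC#C; iodomethane, CI
Why: The sp3 carbanion end of 1,3-dilithiopropyne displaces the primary allylic bromide by SN2 at −78 °C, faster than any attack on the hindered pivalate, and the lithium acetylide 5 left over is C-methylated by MeI, a known one-flask propargylation–methylation of allylic halides.

**Step 5**
Reactants: 6 (3S,6E)-3,7-dimethyldodec-6-en-10-yn-1-yl pivalate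
Product: 8 (3S,6E,10E)-11-bromo-3,7-dimethyldodeca-6,10-dien-1-yl pivalate, via alkenylzirconocene chloride 7 (not isolated)
Conditions: Cp2Zr(H)Cl, THF, rt to 40 °C; then NBS, 0 °C
Reagents that add atoms: N-bromosuccinimide, O=C1CCC(=O)N1Br
Why: syn-Hydrozirconation of the internal alkyne, equilibrated with a slight excess of Cp2Zr(H)Cl so that zirconium rests on the less hindered, methyl-bearing carbon, followed by bromination of the C–Zr bond with retention should give the (E)-2-bromoalk-2-ene; the trisubstituted alkene and the pivalate should not react under these conditions.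

**Step 6**
Reactants: 9 1-bromo-2-methoxy-2-methylpropane
Product: 10 2-(2-methoxy-2-methylpropyl)-4,4,5,5-tetramethyl-1,3,2-dioxaborolane
Conditions: B2pin2, CuI (cat.), PPh3 (cat.), LiOMe, DMF, rt
Reagents that add atoms: bis(pinacolato)diboron, CC1(C)OB(OC1(C)C)B1OC(C)(C)C(C)(C)O1
Why: Copper-catalysed borylation of an unactivated primary alkyl bromide with B2pin2 (boryl-copper species, radical-type activation of the C–Br bond) is insensitive to the neopentyl position and should leave the tertiary methyl ether alone.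

**Step 7**
Reactants: 10 2-(2-methoxy-2-methylpropyl)-4,4,5,5-tetramethyl-1,3,2-dioxaborolane; 11 vinylmagnesium bromide; 8 (3S,6E,10E)-11-bromo-3,7-dimethyldodeca-6,10-dien-1-yl pivalate
Product: 14 (3S,6E,10E,13R)-13-hydroxy-15-methoxy-3,7,11,15-tetramethylhexadeca-6,10-dien-1-yl pivalate, via bromomagnesium vinylborate 12 (not isolated), via secondary pinacol boronic ester 13 (not isolated)
Conditions: 10, 11, NaOTf, THF, 0 °C to rt; then 8, Pd(OAc)2 (cat.), (Sp,Sp)-MandyPhos (cat.), THF, 60 °C; then H2O2, aq NaOH, 0 °C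
Reagents that add atoms: hydrogen peroxide, OO
Why: The vinyl Grignard reagent adds to the boron of 10 to give the four-coordinate borate 12; zerovalent palladium inserts into the C–Br bond of 8, triflate-for-bromide exchange frees a site on the divalent alkenylpalladium, this binds the vinyl group of 12 and triggers an anti 1,2-shift of the C3 alkyl group from boron to C2 (bond C2–C3) with formation of a C1–Pd bond, and reductive elimination then joins C1 to C10 with retention of the (E) geometry. The closest known reaction type is the palladium-catalysed enantioselective conjunctive cross-coupling of vinylboron ate complexes, made from a boronic ester and a vinyl Grignard reagent in the presence of NaOTf, with C(sp2) bromides, followed by stereoretentive peroxide oxidation of the C–B bond. No ring is closed here; both new bonds lie in the open chain, and rings A and B follow in step 9. The one new stereocentre, C2, is set by the chiral ferrocenyl bisphosphine on palladium (catalyst control, the distant C13 centre has no say), and the oxidation keeps it. The step needs the metallate shift to outrun direct transfer of a boron substituent to palladium and β-hydride loss from the alkylpalladium, and it needs the methoxy group to stay in place; the chelating MandyPhos ligand, the halide-free cationic palladium made by NaOTf, the primary migrating carbon C3 and the poor leaving-group ability of a tertiary methoxide from a four-coordinate borate should secure this.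

**Step 8**
Reactants: 14 (3S,6E,10E,13R)-13-hydroxy-15-methoxy-3,7,11,15-tetramethylhexadeca-6,10-dien-1-yl pivalate
Product: 15 (3S,6E,10E,13R)-13-(tert-butyldimethylsilyloxy)-15-methoxy-3,7,11,15-tetramethylhexadeca-6,10-dien-1-yl pivalate
Conditions: TBSCl, imidazole, DMF, rt
Reagents that add atoms: tert-butyldimethylsilyl chloride, CC(C)(C)[Si](C)(C)Cl
Why: Standard silylation of the secondary alcohol masks the C2 oxygen as a bulky, weakly basic ether that should neither ionise nor take part in the cationic step that follows.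

**Step 9**
Reactants: 15 (3S,6E,10E,13R)-13-(tert-butyldimethylsilyloxy)-15-methoxy-3,7,11,15-tetramethylhexadeca-6,10-dien-1-yl pivalate
Product: 16 (2S,5S,9S,10S,13S)-2-(tert-butyldimethylsilyloxy)labd-7-en-15-yl pivalate (2α-silyloxy, 5α-H, 9α-H, 10β-methyl)
Conditions: MeAlCl2, CH2Cl2, −78 °C; aq NaHCO3
Reagents that add atoms: none
Why: Ionisation of the tertiary methyl ether by MeAlCl2 (cationic polyene cyclisation, the alkylaluminium also acting as proton trap) sets off a chair–chair cascade in which C4 adds to C5 of the (E)-C5=C10 alkene (ring A, 6-endo) and C10 then takes C9 of the (E)-C8=C9 alkene (ring B, 6-endo); the C2 silyloxy group sits equatorial to avoid the axial methyl groups on C4 and C10, so the C2 centre dictates the face, anti addition across both alkenes gives 5α-H, 10β-methyl and the equatorial 9β side chain, and kinetic loss of the axial C7 proton from the C8 cation should give the C7=C8 alkene.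

**Step 10**
Reactants: 16 (2S,5S,9S,10S,13S)-2-(tert-butyldimethylsilyloxy)labd-7-en-15-yl pivalate
Product: 17 (2S,5S,9S,10S,13S)-2-(tert-butyldimethylsilyloxy)labd-7-en-15-ol
Conditions: i-Bu2AlH, CH2Cl2, −78 °C; aq Rochelle salt
Reagents that add atoms: none
Why: Hydride reduction of the pivalate to the primary alcohol and 2,2-dimethylpropanol at −78 °C should leave the silyl ether and the trisubstituted alkene untouched.

**Step 11**
Reactants: 18 caffeic acid, (E)-3-(3,4-dihydroxyphenyl)prop-2-enoic acid
Product: 20 (E)-3-[3,4-bis(tert-butyldimethylsilyloxy)phenyl]prop-2-enoic acid, via tris-silylated caffeic acid 19 (not isolated)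
Conditions: TBSCl, imidazole, DMF, rt; then AcOH, THF/H2O, rt
Reagents that add atoms: tert-butyldimethylsilyl chloride, CC(C)(C)[Si](C)(C)Cl
Why: Exhaustive silylation followed by mild acidic hydrolysis of the much more labile silyl ester gives the cinnamic acid with both phenols protected and the (E)-alkene unchanged.

**Step 12**
Reactants: 17 (2S,5S,9S,10S,13S)-2-(tert-butyldimethylsilyloxy)labd-7-en-15-ol; 20 (E)-3-[3,4-bis(tert-butyldimethylsilyloxy)phenyl]prop-2-enoic acid
Product: 21 (2S,5S,9S,10S,13S)-2-(tert-butyldimethylsilyloxy)labd-7-en-15-yl (E)-3-[3,4-bis(tert-butyldimethylsilyloxy)phenyl]prop-2-enoate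
Conditions: DCC, DMAP (cat.), CH2Cl2, 0 °C to rt
Reagents that add atoms: none
Why: Steglich esterification: DCC activates the acid as its O-acylisourea, DMAP passes the acyl group to the unhindered primary C15 alcohol, and no stereocentre is involved.

**Step 13**
Reactants: 21 (2S,5S,9S,10S,13S)-2-(tert-butyldimethylsilyloxy)labd-7-en-15-yl (E)-3-[3,4-bis(tert-butyldimethylsilyloxy)phenyl]prop-2-enoate
Product: 22 (2S,5S,9S,10S,13S)-2-hydroxylabd-7-en-15-yl (E)-3-(3,4-dihydroxyphenyl)prop-2-enoate (CNP0206083.1)
Conditions: HF·pyridine, THF/pyridine, 0 °C to rt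
Reagents that add atoms: none
Why: Fluoride cleaves the two aryl silyl ethers and the equatorial secondary silyl ether in one operation under mildly acidic conditions that should spare the enoate, the catechol and the C7=C8 alkene.

**Compound list**
1 | (S)-citronellol | CC(C)=CCC[C@H](C)CCO | starting material
2 | (3S)-3,7-dimethyloct-6-en-1-yl pivalate | CC(C)=CCC[C@H](C)CCOC(=O)C(C)(C)C | intermediate
3 | (3S,6E)-8-hydroxy-3,7-dimethyloct-6-en-1-yl pivalate | OC/C(C)=C/CC[C@H](C)CCOC(=O)C(C)(C)C | intermediate
4 | (3S,6E)-8-bromo-3,7-dimethyloct-6-en-1-yl pivalate | BrC/C(C)=C/CC[C@H](C)CCOC(=O)C(C)(C)C | intermediate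
5 | lithium acetylide of (3S,6E)-3,7-dimethylundec-6-en-10-yn-1-yl pivalate | [Li]C#CCC/C(C)=C/CC[C@H](C)CCOC(=O)C(C)(C)C | intermediate
6 | (3S,6E)-3,7-dimethyldodec-6-en-10-yn-1-yl pivalate | CC#CCC/C(C)=C/CC[C@H](C)CCOC(=O)C(C)(C)C | intermediate
7 | [(2E,6E,10S)-6,10-dimethyl-12-(pivaloyloxy)dodeca-2,6-dien-2-yl]zirconocene chloride (cyclopentadienyl rings drawn σ-bonded) | Cl[Zr](C1C=CC=C1)(C1C=CC=C1)/C(C)=C/CC/C(C)=C/CC[C@H](C)CCOC(=O)C(C)(C)C | intermediate
8 | (3S,6E,10E)-11-bromo-3,7-dimethyldodeca-6,10-dien-1-yl pivalate | Br/C(C)=C/CC/C(C)=C/CC[C@H](C)CCOC(=O)C(C)(C)C | intermediate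
9 | 1-bromo-2-methoxy-2-methylpropane | COC(C)(C)CBr | starting material
10 | 2-(2-methoxy-2-methylpropyl)-4,4,5,5-tetramethyl-1,3,2-dioxaborolane | COC(C)(C)CB1OC(C)(C)C(C)(C)O1 | intermediate
11 | vinylmagnesium bromide | C=C[Mg]Br | starting material
12 | bromomagnesium (2-methoxy-2-methylpropyl)(vinyl)(pinacolato)borate | COC(C)(C)C[B-]1(C=C)OC(C)(C)C(C)(C)O1.[Mg+]Br | intermediate
13 | (3S,6E,10E,13R)-15-methoxy-3,7,11,15-tetramethyl-13-(4,4,5,5-tetramethyl-1,3,2-dioxaborolan-2-yl)hexadeca-6,10-dien-1-yl pivalate | COC(C)(C)C[C@H](B1OC(C)(C)C(C)(C)O1)C/C(C)=C/CC/C(C)=C/CC[C@H](C)CCOC(=O)C(C)(C)C | intermediate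
14 | (3S,6E,10E,13R)-13-hydroxy-15-methoxy-3,7,11,15-tetramethylhexadeca-6,10-dien-1-yl pivalate | COC(C)(C)C[C@H](O)C/C(C)=C/CC/C(C)=C/CC[C@H](C)CCOC(=O)C(C)(C)C | intermediate
15 | (3S,6E,10E,13R)-13-(tert-butyldimethylsilyloxy)-15-methoxy-3,7,11,15-tetramethylhexadeca-6,10-dien-1-yl pivalate | COC(C)(C)C[C@H](O[Si](C)(C)C(C)(C)C)C/C(C)=C/CC/C(C)=C/CC[C@H](C)CCOC(=O)C(C)(C)C | intermediate
16 | (2S,5S,9S,10S,13S)-2-(tert-butyldimethylsilyloxy)labd-7-en-15-yl pivalate | CC1=CC[C@H]2C(C)(C)C[C@H](O[Si](C)(C)C(C)(C)C)C[C@]2(C)[C@H]1CC[C@H](C)CCOC(=O)C(C)(C)C | intermediate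
17 | (2S,5S,9S,10S,13S)-2-(tert-butyldimethylsilyloxy)labd-7-en-15-ol | CC1=CC[C@H]2C(C)(C)C[C@H](O[Si](C)(C)C(C)(C)C)C[C@]2(C)[C@H]1CC[C@H](C)CCO | intermediate
18 | caffeic acid | OC(=O)/C=C/c1ccc(O)c(O)c1 | starting material
19 | tert-butyldimethylsilyl (E)-3-[3,4-bis(tert-butyldimethylsilyloxy)phenyl]prop-2-enoate | CC(C)(C)[Si](C)(C)OC(=O)/C=C/c1ccc(O[Si](C)(C)C(C)(C)C)c(O[Si](C)(C)C(C)(C)C)c1 | intermediate
20 | (E)-3-[3,4-bis(tert-butyldimethylsilyloxy)phenyl]prop-2-enoic acid | OC(=O)/C=C/c1ccc(O[Si](C)(C)C(C)(C)C)c(O[Si](C)(C)C(C)(C)C)c1 | intermediate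
21 | (2S,5S,9S,10S,13S)-2-(tert-butyldimethylsilyloxy)labd-7-en-15-yl (E)-3-[3,4-bis(tert-butyldimethylsilyloxy)phenyl]prop-2-enoate | CC1=CC[C@H]2C(C)(C)C[C@H](O[Si](C)(C)C(C)(C)C)C[C@]2(C)[C@H]1CC[C@H](C)CCOC(=O)/C=C/c1ccc(O[Si](C)(C)C(C)(C)C)c(O[Si](C)(C)C(C)(C)C)c1 | intermediate
22 | (2S,5S,9S,10S,13S)-2-hydroxylabd-7-en-15-yl (E)-3-(3,4-dihydroxyphenyl)prop-2-enoate (CNP0206083.1) | CC1=CC[C@H]2C(C)(C)C[C@H](O)C[C@]2(C)[C@H]1CC[C@H](C)CCOC(=O)/C=C/c1ccc(O)c(O)c1 | target

**Step count and risks**
Total step count: 13. Longest linear sequence: 11 steps (steps 1, 2, 3, 4, 5, 7, 8, 9, 10, 12, 13).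

The three steps most likely to fail are steps 7, 9 and 5.

Step 7. What may go wrong: direct transfer of the alkyl or vinyl group from boron to palladium (plain cross-coupling) instead of the 1,2-shift, β-elimination of methoxide from borate 12, or a poor enantiofacial bias in the shift. The fallback sets out from bromide 8 and returns at alcohol 14; it brings the C1–C2 unit in as a resolved terminal epoxide and opens it with the alkenyl carbanion. Commercial 2-methylpent-4-en-2-ol is O-methylated (NaH, MeI, THF) to 4-methoxy-4-methylpent-1-ene F1, epoxidised (mCPBA, CH2Cl2, 0 °C) to racemic 2-(2-methoxy-2-methylpropyl)oxirane F2, and resolved by hydrolytic kinetic resolution (chiral (salen)Co(OAc) catalyst, 0.55 equiv H2O) to (S)-2-(2-methoxy-2-methylpropyl)oxirane F3. Bromine–lithium exchange on 8 (t-BuLi, Et2O, −78 °C) should give, with retention of geometry, the alkenyllithium F4, which opens F3 at its CH2 terminus in the presence of BF3·OEt2 (−78 °C) to give 14.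

Step 9. What may go wrong: unselective loss of a proton from the C8 cation (exocyclic C8=C17 or tetrasubstituted C8=C9 alkene), or transfer of chloride or methyl from the aluminate to C8. The fallback sets out from ether 15 and returns at bicycle 16; it ends the cascade on purpose by chloride capture and rebuilds the C7=C8–CH3 unit from the C8 ketone. Cyclisation of 15 with TiCl4 (CH2Cl2, −78 °C, cold quench) should give, by chloride entry anti to the new C9–C10 bond, 8α-chloro-2α-(tert-butyldimethylsilyloxy)labdan-15-yl pivalate F5 with an equatorial chloride. KOtBu in THF can remove HCl only toward the methyl group, because the equatorial C–Cl bond has no anti-periplanar ring hydrogen, and should give 2α-(tert-butyldimethylsilyloxy)labd-8(17)-en-15-yl pivalate F6. Ozonolysis (O3, CH2Cl2/MeOH, −78 °C; Me2S) gives 2α-(tert-butyldimethylsilyloxy)-8-oxo-17-norlabdan-15-yl pivalate F7. Kinetic deprotonation at C7 (LDA, THF, −78 °C) and trapping with PhNTf2 give the C7-enol triflate, 2α-(tert-butyldimethylsilyloxy)-8-(trifluoromethylsulfonyloxy)-17-norlabd-7-en-15-yl pivalate F8. Me2CuLi (Et2O, −20 °C) replaces the triflate by methyl and returns 16.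

Step 5. What may go wrong: zirconium settling partly on the other alkyne carbon, which would give a regioisomeric bromide that is hard to remove, or hydride attack on the pivalate. The fallback sets out from alcohol 3 and returns at bromide 8; it builds the bromoalkene by a B-alkyl Suzuki–Miyaura coupling whose regiochemistry is fixed by the halide pattern of the partner. Oxidation of 3 (MnO2, CH2Cl2) gives (3S,6E)-3,7-dimethyl-8-oxooct-6-en-1-yl pivalate F9, and Wittig methylenation (Ph3P=CH2, THF, 0 °C) gives (3S,6E)-3,7-dimethylnona-6,8-dien-1-yl pivalate F10. Hydroboration of the terminal vinyl group with 9-BBN (THF, 0 °C to rt) gives the B-alkyl-9-borabicyclo[3.3.1]nonane F11. This is coupled with (E)-2-bromo-1-iodoprop-1-ene F12 (made from propyne and IBr, CH2Cl2, −78 °C) at the carbon–iodine bond (Pd(dppf)Cl2 cat., Cs2CO3, DMF/THF/H2O, rt), which should leave the bromine in place and give 8.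

**Further compounds**
F1 | step 7 | 4-methoxy-4-methylpent-1-ene | C=CCC(C)(C)OC
F2 | step 7 | racemic 2-(2-methoxy-2-methylpropyl)oxirane | COC(C)(C)CC1CO1
F3 | step 7 | (S)-2-(2-methoxy-2-methylpropyl)oxirane | COC(C)(C)C[C@H]1CO1
F4 | step 7 | alkenyllithium from 8, [(10S)-6,10-dimethyl-12-(pivaloyloxy)dodeca-2,6-dien-2-yl]lithium with lithium in the place of bromine | [Li]/C(C)=C/CC/C(C)=C/CC[C@H](C)CCOC(=O)C(C)(C)C
F5 | step 9 | 8α-chloro-2α-(tert-butyldimethylsilyloxy)labdan-15-yl pivalate | C[C@@]1(Cl)CC[C@H]2C(C)(C)C[C@H](O[Si](C)(C)C(C)(C)C)C[C@]2(C)[C@H]1CC[C@H](C)CCOC(=O)C(C)(C)C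
F6 | step 9 | 2α-(tert-butyldimethylsilyloxy)labd-8(17)-en-15-yl pivalate | C=C1CC[C@H]2C(C)(C)C[C@H](O[Si](C)(C)C(C)(C)C)C[C@]2(C)[C@H]1CC[C@H](C)CCOC(=O)C(C)(C)C
F7 | step 9 | 2α-(tert-butyldimethylsilyloxy)-8-oxo-17-norlabdan-15-yl pivalate | O=C1CC[C@H]2C(C)(C)C[C@H](O[Si](C)(C)C(C)(C)C)C[C@]2(C)[C@H]1CC[C@H](C)CCOC(=O)C(C)(C)C
F8 | step 9 | 2α-(tert-butyldimethylsilyloxy)-8-(trifluoromethylsulfonyloxy)-17-norlabd-7-en-15-yl pivalate | O=S(=O)(OC1=CC[C@H]2C(C)(C)C[C@H](O[Si](C)(C)C(C)(C)C)C[C@]2(C)[C@H]1CC[C@H](C)CCOC(=O)C(C)(C)C)C(F)(F)F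
F9 | step 5 | (3S,6E)-3,7-dimethyl-8-oxooct-6-en-1-yl pivalate | O=C/C(C)=C/CC[C@H](C)CCOC(=O)C(C)(C)C
F10 | step 5 | (3S,6E)-3,7-dimethylnona-6,8-dien-1-yl pivalate | C=C/C(C)=C/CC[C@H](C)CCOC(=O)C(C)(C)C
F11 | step 5 | (3S,6E)-9-(9-borabicyclo[3.3.1]nonan-9-yl)-3,7-dimethylnon-6-en-1-yl pivalate | B1(CC/C(C)=C/CC[C@H](C)CCOC(=O)C(C)(C)C)C2CCCC1CCC2
F12 | step 5 | (E)-2-bromo-1-iodoprop-1-ene | Br/C(C)=C/I
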